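## Analysis of the target

The target is a lignan dimer. One half is an olivil-type oxolane (ring B) carrying ring A on C7, CH2OH on C8, and on C8' a tertiary hydroxyl and the isovanillyl CH2 (C7'). The other half is a cycloolivil-type 1-aryltetralin with pendant ring C on C1 and fused ring D. The halves are joined by a biaryl bond between the two guaiacyl rings A and C, each ortho to its phenol.

There are six stereocentres in two triads. In the oxolane, C7 is S, C8 is R and C8' is S: ring A is trans to the C8 CH2OH, and the C7' benzyl is cis to it. In the tetralin, C1, C2 and C3 are all S: ring C is trans to the C2 CH2OH, and the C3 hydroxyl is cis to it. The triads lie on opposite sides of the biaryl bond, so neither can steer the other and each must be set in the absolute sense.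

The sensitive sites are the C7–O bond, the two tertiary carbinols and four oxidisable phenols. With a free para-hydroxyl on ring A, the C7–O bond ionises in acid and is open to hydrogenolysis; the cation would attack a neighbouring arene. Each tertiary carbinol sits β to a benzylic carbon.

The synthesis is hard for two reasons. Nine hydroxyls of three kinds must be told apart. The C8' carbinol has its benzyl group on the face of the oxolane already occupied by the C8 substituent, which is the contrasteric outcome for addition to a tetrahydrofuran-3-one.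

The strategy rests on one observation: joining O9 to C7' turns the oxolane half into a cis-fused dioxabicyclo[3.3.0]octane with the hydroxyl on the bridgehead C8'. Cis fusion is the only possible fusion there, so it fixes C7' and C9 on the same face.

## Retrosynthetic reasoning

**Unmasking (32 from 31 from 30).** The last two operations only free oxygen. Five benzyl ethers fall in one hydrogenolysis of 31, and the sulfonate on ring A of 30 is hydrolysed just before. Ring A oxygen stays an electron-poor sulfonate until every acidic or Lewis acidic step is over, because a free or alkylated para-oxygen would make C7–O the first bond to ionise.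

**C7'–H and O9–H (30 from 29).** C7' of 30 is a methylene and C9 carries a free hydroxyl. Reconnecting O9 to C7' gives the bicyclic furofuranol 29. The forward step must cleave only the C7'–O bond reductively. It is the one benzylic C–O bond para to a methoxy group, while C7–O is para to the sulfonate.

**C7'–C8' (29 from 28), the key disconnection.** This bond joins the carbinol carbon to the benzylic carbon. Cutting it leaves a ketone at C8' and an isovanillyl ether on O9 in 28. The gain is that the carbinol configuration is no longer a question of facial selectivity; it follows from ring fusion to C8. The forward reaction must move a C7' hydrogen to the carbonyl oxygen and join the two radical centres.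

**O–C9' and C8'–C9' (28 from 27 from 26 from 25).** The ring CH2 of the oxolanone is cut twice: the ether bond goes back to chloroketone 27, and the C8'–C9' bond to the Weinreb amide 26 of aldol adduct 25. This places the ketone without ketal protection and without ever enolising C8.

**C7–C8 (25 from 17 and 23).** An anti-aldol disconnection gives the biaryl aldehyde 17 and the imide 23, which already carries the isovanillyl ether. The auxiliary 6 sets both centres of this triad in the absolute sense. A racemic ring construction on an enantiopure tetralin would give a mixture of diastereomers that differ only at remote centres.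

**Biaryl bond (17 from 14 and 16).** The bond between rings A and C is cut into the tetralin bromide 14 and the boronate 16. Both ortho positions carry oxygen, and the sulfonate of 16 is inert to the chosen palladium catalyst.

**C3–O and C4–H (14 from 13 from 12 from 11).** The tertiary carbinol comes from opening epoxide 12 with hydride at the benzylic C4. The epoxide comes from the dihydronaphthalene diol 11, where the C9 hydroxyl directs the oxidant to its own face.

**C1–C8a and C1–C2 (11 from 10 from 9 from 8 and 2).** The carbocycle is opened at the bond from C1 to ring D (Friedel–Crafts), then at C1–C2 (aldol). The aldol sets C2 through the auxiliary 6. C1 is set in the ring closure, trans to C2.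

**Building blocks.** Imide 8 comes from the Stobbe half-ester 5, which is made from 3 and 4. Imide 23 comes from acid 21, made from 18 and 19. Boronate 16 comes from 15, and both 15 and 2 come from 1.

## Alternatives that were turned down

**Alternative 1: acid-triggered oxolane-to-tetralin rearrangement.**
- Disconnection: the C1–C8a bond of the tetralin, at the dimer stage.
- Forward key step: acid ionises the C7–O bond of the vanillyl-bearing oxolane of the bis-oxolane A2, and the vanillyl ring closes onto the cation to give the monoacetate A1.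
- For: this isomerisation is known for olivil-type oxolanes, gives the 1,2-trans tetralin, and would let both halves be grown in two directions from one symmetric biaryl dialdehyde. On step count it is potentially stronger than the chosen route.
- Against: rings A and C of A2 are constitutionally alike, so both C7–O bonds ionise at similar rates. Only the acetate on the isovanillyl ring distinguishes the two cations, and the second one can still close para to the acetoxy group, epimerise C7 or be trapped. A2 also needs the C8' carbinol built twice, which is the very problem the Norrish–Yang step solves.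
- Comparison: the chosen route closes the tetralin on a monomer (9 to 10), where only one benzylic position exists. The finished oxolane never meets acid while ring A is electron-rich.

**Alternative 2: ring D by alkyne cyclotrimerisation.**
- Disconnection: three bonds of ring D (C4a–C8a, C5–C6, C7–C8).
- Forward key step: RhCl(PPh3)3 (monovalent rhodium) cyclotrimerises the silicon-tethered triyne A4 to the tetralin A3, closing arene, carbocycle and a temporary siloxane ring together.
- For: it is convergent, and the tether fixes the substitution pattern of ring D.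
- Against: ring D is an ordinary guaiacyl ring. A4 must already carry C1, C2 and C3 on an open chain, so the cyclisation sets none of the six stereocentres. The ynol ether is fragile. After A3, the silicon must still be oxidised to the phenol and the whole oxolane half built from the masked aldehyde.
- Comparison: in the chosen route ring D comes intact from aldehyde 3 and the Friedel–Crafts closure (step 5) also sets C1. The alternative is equal on regiocontrol of ring D and weaker on step economy and stereocontrol.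

**Alternative 3: ring C from a 2-pyrone and an ynol ether.**
- Disconnection: two bonds of ring C (C5–C6 and C3–C4).
- Forward key step: the silyl ynol ether A7 adds across C3 and C6 of the pyrone A6, and decarboxylative aromatisation gives the fully protected target A5.
- For: it joins two complete halves late and makes the doubly ortho-oxygenated biaryl without a cross-coupling. On late-stage convergence it is stronger than the chosen route.
- Against: A7 must already contain the finished oxolane with its C8' carbinol, so the alternative presupposes the hardest stereocentre and does not create it. Diene and dienophile are both electron-rich, so the cycloaddition needs forcing conditions that the benzylic ether and the tertiary silyl ether may not survive.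
- Comparison: the chosen route makes the biaryl by a routine Suzuki coupling at the robust aldehyde stage (step 12) and spends its risk on the step that creates C8'.

Key step: step 19

## Remarks and assumptions

- Locants follow lignan practice. In the tetralin, C1 carries ring C, C2 carries CH2O (C9), C3 is the carbinol carbon carrying C9', and ring D is C4a to C8a. In the oxolane half, C7 carries ring A, C8 carries C9, C8' is the carbonyl or carbinol carbon, C9' is the ring CH2 and C7' is the isovanillyl benzylic carbon.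
- Abbreviations used in names:
  - Xc = (4S)-4-benzyl-2-oxo-1,3-oxazolidin-3-yl.
  - IsoV = 3-(benzyloxy)-4-methoxyphenyl.
  - T = (1S,2S,3S)-7-(benzyloxy)-2,3-bis[(benzyloxy)methyl]-3-hydroxy-6-methoxy-1,2,3,4-tetrahydronaphthalen-1-yl.
  - ArA = 3-methoxy-4-(tosyloxy)-5-[2-(benzyloxy)-3-methoxy-5-T-phenyl]phenyl.
- Assumption: the magnesium-catalysed anti-aldol of an N-acyl oxazolidinone is taken to react through the chelated Z-enolate on the face away from the benzyl group, as in enolate alkylation. On that basis the (S)-auxiliary 6 gives the (2R,3S) adduct 25.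
- Compounds 1, 3, 4, 6, 18 and 19 are catalogue chemicals.

## Route

Step 1
Reactants: 1 5-bromovanillin
Product: 2 4-(benzyloxy)-3-bromo-5-methoxybenzaldehyde
Conditions: BnBr, K2CO3, DMF, 60 °C
Reagents that add atoms: benzyl bromide, BrCc1ccccc1
Why: Williamson etherification of the phenoxide; the benzyl ether lasts to the final hydrogenolysis and the bromide is the later coupling handle of ring C.

Step 2
Reactants: 3 4-(benzyloxy)-3-methoxybenzaldehyde; 4 dimethyl succinate
Product: 5 (E)-4-[4-(benzyloxy)-3-methoxyphenyl]-3-(methoxycarbonyl)but-3-enoic acid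
Conditions: NaOMe, MeOH, reflux; then aq. HCl
Reagents that add atoms: none
Why: Stobbe condensation; the paraconate intermediate opens irreversibly to the E half-ester, which places ring D cis to the CH2CO2H arm, the geometry the later ring closure needs.

Step 3
Reactants: 5 Stobbe half-ester; 6 (S)-4-benzyl-1,3-oxazolidin-2-one
Product: 8 methyl (E)-3-[4-(benzyloxy)-3-methoxyphenyl]-2-(2-oxo-2-Xc-ethyl)acrylate, via mixed pivalic anhydride 7 (not isolated)
Conditions: PivCl, Et3N, THF, −20 °C; then 6, LiCl, −20 °C to rt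
Reagents that add atoms: pivaloyl chloride, CC(C)(C)C(=O)Cl (its atoms are in 7 only)
Why: N-acylation of the oxazolidinone through a mixed anhydride, which is attacked at the less hindered acyl carbon; the conjugated methyl ester is untouched.

Step 4
Reactants: 8 N-acyl oxazolidinone; 2 ring C aldehyde
Product: 9 syn-aldol adduct Xc–CO–(2S)-CH[C(CO2Me)=CH-aryl]–(3S)-CH(OH)–(4-benzyloxy-3-bromo-5-methoxyphenyl)
Conditions: n-Bu2BOTf, i-Pr2NEt, CH2Cl2, −78 to 0 °C; 2, −78 to 0 °C; then H2O2, pH 7 buffer, MeOH, 0 °C
Reagents that add atoms: none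
Why: Evans boron aldol through the Z-enolate and a chair transition state with the aldehyde on the face away from the auxiliary benzyl group; this sets C2 of the tetralin, while the carbinol centre is ionised in step 5 and need not be controlled.

Step 5
Reactants: 9 syn-aldol adduct
Product: 10 methyl (1S,2R)-7-(benzyloxy)-1-(4-benzyloxy-3-bromo-5-methoxyphenyl)-6-methoxy-2-(Xc-carbonyl)-1,2-dihydronaphthalene-3-carboxylate
Conditions: TFA, CH2Cl2, −20 to 0 °C
Reagents that add atoms: none
Why: Intramolecular Friedel–Crafts alkylation; the para-alkoxybenzylic cation at C1 is attacked by ring D para to its methoxy group, closing the six-membered ring. Ring C should enter trans to the acyl group on C2, both ending pseudoaxial, which sets C1.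

Step 6
Reactants: 10 dihydronaphthalene imide ester
Product: 11 [(1S,2R)-7-(benzyloxy)-1-(4-benzyloxy-3-bromo-5-methoxyphenyl)-6-methoxy-1,2-dihydronaphthalene-2,3-diyl]dimethanol
Conditions: LiAlH4, THF, −10 to 0 °C
Reagents that add atoms: none
Why: Hydride reduction of the imide, with release of the auxiliary, and 1,2-reduction of the conjugated ester; the aryl bromide and the styrenic double bond should survive at this temperature.

Step 7
Reactants: 11 allylic and homoallylic diol
Product: 12 (1S,2S,3S,4S)-3,4-epoxide of 11 (oxirane oxygen on the face of the C2 hydroxymethyl group)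
Conditions: VO(acac)2 (5 mol %), t-BuOOH, CH2Cl2, 0 °C; neutral work-up, used crude
Reagents that add atoms: tert-butyl hydroperoxide, CC(C)(C)OO
Why: Hydroxyl-directed epoxidation; the pseudoaxial C9 hydroxymethyl lies over the C3=C4 bond and, with the allylic C9' hydroxyl, anchors the vanadium peroxide on that face, while the pseudoaxial ring C shields the other face. This sets C3.

Step 8
Reactants: 12 epoxy diol
Product: 13 (1S,2S,3S)-7-(benzyloxy)-1-(4-benzyloxy-3-bromo-5-methoxyphenyl)-2,3-bis(hydroxymethyl)-6-methoxy-1,2,3,4-tetrahydronaphthalen-3-ol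
Conditions: LiAlH4, THF, 0 °C to rt
Reagents that add atoms: none
Why: SN2 opening of the epoxide by hydride at the secondary benzylic C4; C3 is quaternary and cannot be attacked, so the tertiary carbinol keeps the configuration set in step 7.

Step 9
Reactants: 13 triol
Product: 14 (1S,2S,3S)-7-(benzyloxy)-1-(4-benzyloxy-3-bromo-5-methoxyphenyl)-2,3-bis[(benzyloxy)methyl]-6-methoxy-1,2,3,4-tetrahydronaphthalen-3-ol
Conditions: NaH (2.3 equiv), BnBr (2.2 equiv), n-Bu4NI (cat.), THF–DMF, 0 °C to rt
Reagents that add atoms: benzyl bromide, BrCc1ccccc1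
Why: Williamson etherification of the two primary alkoxides; the hindered tertiary hydroxyl reacts much more slowly and is left free, since it is inert in all later steps.

Step 10
Reactants: 1 5-bromovanillin
Product: 15 2-bromo-4-formyl-6-methoxyphenyl 4-methylbenzenesulfonate
Conditions: TsCl, Et3N, DMAP (cat.), CH2Cl2, 0 °C to rt
Reagents that add atoms: p-toluenesulfonyl chloride, Cc1ccc(S(=O)(=O)Cl)cc1
Why: O-sulfonylation; the tosylate withstands bases, organometallics and Lewis acids, and makes ring A too electron-poor for C7–O to ionise later.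

Step 11
Reactants: 15 aryl bromide
Product: 16 4-formyl-2-methoxy-6-(4,4,5,5-tetramethyl-1,3,2-dioxaborolan-2-yl)phenyl 4-methylbenzenesulfonate
Conditions: B2pin2, Pd(dppf)Cl2 (3 mol %), KOAc, 1,4-dioxane, 90 °C
Reagents that add atoms: bis(pinacolato)diboron, CC1(C)OB(OC1(C)C)B1OC(C)(C)C(C)(C)O1
Why: Miyaura borylation of the electron-poor aryl bromide; aldehyde and aryl sulfonate are inert to this catalyst.

Step 12
Reactants: 14 tetralin bromide; 16 boronate
Product: 17 biaryl aldehyde ArA–CHO
Conditions: Pd(dppf)Cl2 (5 mol %), K3PO4, 1,4-dioxane–H2O, 85 °C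
Reagents that add atoms: none
Why: Suzuki–Miyaura coupling forms the ring A to ring C bond; only the C–Br bond undergoes oxidative addition, because aryl tosylates do not react with this diphosphine catalyst.

Step 13
Reactants: 18 [3-(benzyloxy)-4-methoxyphenyl]methanol; 19 methyl acrylate
Product: 21 3-(IsoV-methoxy)propanoic acid, via methyl ester 20 (not isolated)
Conditions: KOt-Bu (10 mol %), THF, 0 °C to rt; then LiOH, H2O, rt; aq. HCl
Reagents that add atoms: lithium hydroxide, [Li+].[OH-]
Why: Base-catalysed oxa-Michael addition of the benzylic alkoxide to the acrylate, then saponification in the same flask.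

Step 14
Reactants: 21 acid; 6 (S)-4-benzyl-1,3-oxazolidin-2-one
Product: 23 Xc–CO–CH2CH2–O–CH2–IsoV, via mixed pivalic anhydride 22 (not isolated)
Conditions: PivCl, Et3N, THF, −20 °C; then 6, LiCl, rt
Reagents that add atoms: pivaloyl chloride, CC(C)(C)C(=O)Cl (its atoms are in 22 only)
Why: Same N-acylation as in step 3; the isovanillyl ether is carried from here on as the future C7' and its ring.

Step 15
Reactants: 17 biaryl aldehyde; 23 imide (1.5 equiv)
Product: 25 anti-aldol adduct Xc–CO–(2R)-CH(CH2OCH2-IsoV)–(3S)-CH(OH)–ArA, via trimethylsilyl ether 24 (not isolated)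
Conditions: MgCl2 (20 mol %), Et3N, Me3SiCl, EtOAc, rt; then TFA (cat.), MeOH, rt
Reagents that add atoms: chlorotrimethylsilane, C[Si](C)(C)Cl (its atoms are in 24 only)
Why: Evans magnesium-catalysed anti-aldol of an N-acyl oxazolidinone with a non-enolisable aromatic aldehyde; the chelated Z-enolate is attacked on the face away from the auxiliary benzyl group (C8) and the anti relation sets C7, while silylation of the aldolate stops retro-aldol equilibration. Any silyl ether formed on the tertiary hydroxyl is cleaved in the same methanolysis.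

Step 16
Reactants: 25 anti-aldol adduct
Product: 26 Weinreb amide MeO(Me)N–CO–(2R)-CH(CH2OCH2-IsoV)–(3S)-CH(OH)–ArA
Conditions: MeNH(OMe)·HCl, AlMe3, CH2Cl2, −10 to 0 °C
Reagents that add atoms: N,O-dimethylhydroxylamine hydrochloride, CNOC.Cl
Why: Transamination of the imide by the aluminium amide, assisted by the free β-hydroxyl as its aluminium alkoxide; the auxiliary is released and neither stereocentre is touched.

Step 17
Reactants: 26 Weinreb amide
Product: 27 (3R,4S)-4-ArA-1-chloro-4-hydroxy-3-(IsoV-methoxymethyl)butan-2-one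
Conditions: ICH2Cl, MeLi·LiBr, THF, −78 °C; then aq. NH4Cl
Reagents that add atoms: chloroiodomethane, ClCI
Why: Chloromethyllithium, formed in situ by iodine–lithium exchange, adds once to the Weinreb amide because the chelated tetrahedral adduct holds until the quench; the alkoxides formed from the two hydroxyls stay inert.

Step 18
Reactants: 27 chloromethyl ketone
Product: 28 (4R,5S)-5-ArA-4-(IsoV-methoxymethyl)dihydrofuran-3(2H)-one
Conditions: K2CO3, NaI (cat.), MeCN, 0 °C to rt
Reagents that add atoms: none
Why: Intramolecular Williamson etherification (5-exo-tet) of the benzylic hydroxyl on the activated α-halo ketone carbon; the anti adduct gives the 2,3-trans ketone directly, which is also the more stable epimer at C8.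

Step 19
Reactants: 28 tetrahydrofuran-3-one
Product: 29 (7S,8R,7'R,8'S) cis-fused furofuranol: 2-ArA-6-IsoV-3,7-dioxabicyclo[3.3.0]octan-5-ol (hydroxyl on the bridgehead C8' next to C7')
Conditions: hν (medium-pressure Hg lamp, Pyrex filter, λ > 300 nm), degassed benzene (5 mM), 20 °C
Reagents that add atoms: none
Why: Excitation of the n,π* band of the ketone is followed by transfer of a C7' hydrogen to the carbonyl oxygen through a seven-membered transition state (1,6-transfer of the δ-hydrogen); this C–H bond is benzylic and α to the ether oxygen, and the ketone has no abstractable γ-hydrogen. The resulting 1,5-biradical (ketyl carbon C8', benzylic carbon C7') cannot fragment by β-scission as a 1,4-biradical would, so it collapses by radical–radical combination. The closest known reaction type is the Norrish–Yang photocyclisation of β-alkoxy ketones to tetrahydrofuran-3-ols, which has been used to reach bridgehead-hydroxy furofuran lignans. The one new ring is a five-membered oxolane, closed by joining the two ends of the 1,5-biradical across C7'–C8'. C8' is controlled by C8: the tether starts at C9, so the new bond can form only on the face of the ketyl that carries the arm, the bicycle is necessarily cis-fused and the hydroxyl ends cis to H8. At C7' the aryl group should prefer the convex face, but this configuration is of no consequence because step 20 turns C7' into a methylene. The step needs hydrogen abstraction to outrun α-cleavage and excited-state quenching; the doubly activated δ-hydrogen held near the carbonyl, the Pyrex cut-off that leaves the aryl sulfonate and benzyl ethers unexcited, and high dilution without oxygen are meant to secure this.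

Step 20
Reactants: 29 furofuranol
Product: 30 (7S,8R,8'S)-oxolane ArA–C7, CH2OH on C8, OH and CH2–IsoV on C8' (ring A tosylate, five benzyl ethers)
Conditions: Et3SiH (excess), BF3·OEt2, CH2Cl2, −60 to −20 °C; aq. NaHCO3
Reagents that add atoms: none
Why: Ionic hydrogenation of a benzylic ether; only C7'–O is para to a methoxy group and can ionise, whereas C7–O is para to the sulfonate, and the cation is captured by the silane to give the C7' methylene and the free C9 hydroxyl. C7, C8 and C8' are not involved.

Step 21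
Reactants: 30 ring A tosylate
Product: 31 ring A phenol of 30
Conditions: KOH, 1,4-dioxane–H2O, 90 °C; then aq. NH4Cl
Reagents that add atoms: none
Why: Hydrolysis of the aryl sulfonate by attack of hydroxide at sulfur; it is done in the absence of alcohols so that no alkyl tosylate can re-alkylate the phenoxide, and only after the last acidic step.

Step 22
Reactants: 31 penta-O-benzyl ether
Product: 32 target CNP0252244.1
Conditions: H2 (1 atm), Pd/C (10 %), EtOAc–MeOH, rt
Reagents that add atoms: none
Why: Neutral hydrogenolysis of the three aryl and two alkyl benzyl ethers; it is stopped at full conversion so that the benzylic C7–O bond of the oxolane is not reduced.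

## Compound list

1 | 5-bromovanillin (3-bromo-4-hydroxy-5-methoxybenzaldehyde) | COc1cc(C=O)cc(Br)c1O | starting material
2 | 4-(benzyloxy)-3-bromo-5-methoxybenzaldehyde | COc1cc(C=O)cc(Br)c1OCc1ccccc1 | intermediate
3 | 4-(benzyloxy)-3-methoxybenzaldehyde | COc1cc(C=O)ccc1OCc1ccccc1 | starting material
4 | dimethyl succinate | COC(=O)CCC(=O)OC | starting material
5 | (E)-4-[4-(benzyloxy)-3-methoxyphenyl]-3-(methoxycarbonyl)but-3-enoic acid | COC(=O)/C(CC(=O)O)=C/c1ccc(OCc2ccccc2)c(OC)c1 | intermediate
6 | (S)-4-benzyl-1,3-oxazolidin-2-one | O=C1OC[C@H](Cc2ccccc2)N1 | starting material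
7 | mixed pivalic anhydride of 5 | COC(=O)/C(CC(=O)OC(=O)C(C)(C)C)=C/c1ccc(OCc2ccccc2)c(OC)c1 | intermediate
8 | methyl (E)-3-[4-(benzyloxy)-3-methoxyphenyl]-2-(2-oxo-2-Xc-ethyl)acrylate | COC(=O)/C(CC(=O)N1[C@@H](Cc2ccccc2)COC1=O)=C/c1ccc(OCc2ccccc2)c(OC)c1 | intermediate
9 | (2S,3S) syn-aldol adduct of 8 and 2 | COC(=O)/C(=C/c1ccc(OCc2ccccc2)c(OC)c1)[C@@H]([C@H](O)c1cc(OC)c(OCc2ccccc2)c(Br)c1)C(=O)N1[C@@H](Cc2ccccc2)COC1=O | intermediate
10 | methyl (1S,2R)-7-(benzyloxy)-1-(4-benzyloxy-3-bromo-5-methoxyphenyl)-6-methoxy-2-(Xc-carbonyl)-1,2-dihydronaphthalene-3-carboxylate | COC(=O)C1=Cc2cc(OC)c(OCc3ccccc3)cc2[C@H](c2cc(OC)c(OCc3ccccc3)c(Br)c2)[C@H]1C(=O)N1[C@@H](Cc2ccccc2)COC1=O | intermediate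
11 | [(1S,2R)-7-(benzyloxy)-1-(4-benzyloxy-3-bromo-5-methoxyphenyl)-6-methoxy-1,2-dihydronaphthalene-2,3-diyl]dimethanol | OCC1=Cc2cc(OC)c(OCc3ccccc3)cc2[C@H](c2cc(OC)c(OCc3ccccc3)c(Br)c2)[C@H]1CO | intermediate
12 | (1S,2S,3S,4S)-3,4-epoxide of 11 | OC[C@]12O[C@H]1c1cc(OC)c(OCc3ccccc3)cc1[C@H](c1cc(OC)c(OCc3ccccc3)c(Br)c1)[C@H]2CO | intermediate
13 | (1S,2S,3S)-7-(benzyloxy)-1-(4-benzyloxy-3-bromo-5-methoxyphenyl)-2,3-bis(hydroxymethyl)-6-methoxy-1,2,3,4-tetrahydronaphthalen-3-ol | Brc1cc([C@H]2c3cc(OCc4ccccc4)c(OC)cc3C[C@@](O)(CO)[C@@H]2CO)cc(OC)c1OCc1ccccc1 | intermediate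
14 | (1S,2S,3S)-7-(benzyloxy)-1-(4-benzyloxy-3-bromo-5-methoxyphenyl)-2,3-bis[(benzyloxy)methyl]-6-methoxy-1,2,3,4-tetrahydronaphthalen-3-ol | Brc1cc([C@H]2c3cc(OCc4ccccc4)c(OC)cc3C[C@@](O)(COCc3ccccc3)[C@@H]2COCc2ccccc2)cc(OC)c1OCc1ccccc1 | intermediate
15 | 2-bromo-4-formyl-6-methoxyphenyl 4-methylbenzenesulfonate | COc1cc(C=O)cc(Br)c1OS(=O)(=O)c1ccc(C)cc1 | intermediate
16 | 4-formyl-2-methoxy-6-(4,4,5,5-tetramethyl-1,3,2-dioxaborolan-2-yl)phenyl 4-methylbenzenesulfonate | COc1cc(C=O)cc(B2OC(C)(C)C(C)(C)O2)c1OS(=O)(=O)c1ccc(C)cc1 | intermediate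
17 | biaryl aldehyde ArA–CHO | O=Cc1cc(OC)c(OS(=O)(=O)c2ccc(C)cc2)c(-c2cc([C@H]3c4cc(OCc5ccccc5)c(OC)cc4C[C@@](O)(COCc4ccccc4)[C@@H]3COCc3ccccc3)cc(OC)c2OCc2ccccc2)c1 | intermediate
18 | [3-(benzyloxy)-4-methoxyphenyl]methanol | COc1ccc(CO)cc1OCc1ccccc1 | starting material
19 | methyl acrylate | C=CC(=O)OC | starting material
20 | methyl 3-(IsoV-methoxy)propanoate | COc1ccc(COCCC(=O)OC)cc1OCc1ccccc1 | intermediate
21 | 3-(IsoV-methoxy)propanoic acid | COc1ccc(COCCC(=O)O)cc1OCc1ccccc1 | intermediate
22 | mixed pivalic anhydride of 21 | COc1ccc(COCCC(=O)OC(=O)C(C)(C)C)cc1OCc1ccccc1 | intermediate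
23 | (4S)-4-benzyl-3-[3-(IsoV-methoxy)propanoyl]-1,3-oxazolidin-2-one | COc1ccc(COCCC(=O)N2[C@@H](Cc3ccccc3)COC2=O)cc1OCc1ccccc1 | intermediate
24 | O-trimethylsilyl ether of 25 | COc1ccc(COC[C@H]([C@H](O[Si](C)(C)C)c2cc(OC)c(OS(=O)(=O)c3ccc(C)cc3)c(-c3cc([C@H]4c5cc(OCc6ccccc6)c(OC)cc5C[C@@](O)(COCc5ccccc5)[C@@H]4COCc4ccccc4)cc(OC)c3OCc3ccccc3)c2)C(=O)N2[C@@H](Cc3ccccc3)COC2=O)cc1OCc1ccccc1 | intermediate
25 | (2R,3S) anti-aldol adduct Xc–CO–CH(CH2OCH2-IsoV)–CH(OH)–ArA | COc1ccc(COC[C@H]([C@H](O)c2cc(OC)c(OS(=O)(=O)c3ccc(C)cc3)c(-c3cc([C@H]4c5cc(OCc6ccccc6)c(OC)cc5C[C@@](O)(COCc5ccccc5)[C@@H]4COCc4ccccc4)cc(OC)c3OCc3ccccc3)c2)C(=O)N2[C@@H](Cc3ccccc3)COC2=O)cc1OCc1ccccc1 | intermediate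
26 | (2R,3S) Weinreb amide of 25 | COc1ccc(COC[C@H]([C@H](O)c2cc(OC)c(OS(=O)(=O)c3ccc(C)cc3)c(-c3cc([C@H]4c5cc(OCc6ccccc6)c(OC)cc5C[C@@](O)(COCc5ccccc5)[C@@H]4COCc4ccccc4)cc(OC)c3OCc3ccccc3)c2)C(=O)N(C)OC)cc1OCc1ccccc1 | intermediate
27 | (3R,4S)-4-ArA-1-chloro-4-hydroxy-3-(IsoV-methoxymethyl)butan-2-one | COc1ccc(COC[C@H]([C@H](O)c2cc(OC)c(OS(=O)(=O)c3ccc(C)cc3)c(-c3cc([C@H]4c5cc(OCc6ccccc6)c(OC)cc5C[C@@](O)(COCc5ccccc5)[C@@H]4COCc4ccccc4)cc(OC)c3OCc3ccccc3)c2)C(=O)CCl)cc1OCc1ccccc1 | intermediate
28 | (4R,5S)-5-ArA-4-(IsoV-methoxymethyl)dihydrofuran-3(2H)-one (key-step precursor) | COc1ccc(COC[C@H]2C(=O)CO[C@@H]2c2cc(OC)c(OS(=O)(=O)c3ccc(C)cc3)c(-c3cc([C@H]4c5cc(OCc6ccccc6)c(OC)cc5C[C@@](O)(COCc5ccccc5)[C@@H]4COCc4ccccc4)cc(OC)c3OCc3ccccc3)c2)cc1OCc1ccccc1 | intermediate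
29 | (7S,8R,7'R,8'S) cis-fused bridgehead-hydroxy furofuran (key-step product) | COc1ccc([C@H]2OC[C@H]3[C@]2(O)CO[C@@H]3c2cc(OC)c(OS(=O)(=O)c3ccc(C)cc3)c(-c3cc([C@H]4c5cc(OCc6ccccc6)c(OC)cc5C[C@@](O)(COCc5ccccc5)[C@@H]4COCc4ccccc4)cc(OC)c3OCc3ccccc3)c2)cc1OCc1ccccc1 | intermediate
30 | (7S,8R,8'S) ring-opened oxolane with ring A tosylate and five benzyl ethers | COc1ccc(C[C@@]2(O)CO[C@H](c3cc(OC)c(OS(=O)(=O)c4ccc(C)cc4)c(-c4cc([C@H]5c6cc(OCc7ccccc7)c(OC)cc6C[C@@](O)(COCc6ccccc6)[C@@H]5COCc5ccccc5)cc(OC)c4OCc4ccccc4)c3)[C@H]2CO)cc1OCc1ccccc1 | intermediate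
31 | ring A phenol of 30 (penta-O-benzyl target) | COc1ccc(C[C@@]2(O)CO[C@H](c3cc(OC)c(O)c(-c4cc([C@H]5c6cc(OCc7ccccc7)c(OC)cc6C[C@@](O)(COCc6ccccc6)[C@@H]5COCc5ccccc5)cc(OC)c4OCc4ccccc4)c3)[C@H]2CO)cc1OCc1ccccc1 | intermediate
32 | CNP0252244.1 | COc1ccc(C[C@@]2(O)CO[C@H](c3cc(OC)c(O)c(-c4cc([C@H]5c6cc(O)c(OC)cc6C[C@@](O)(CO)[C@@H]5CO)cc(OC)c4O)c3)[C@H]2CO)cc1O | target

## Step count and least certain steps

Total: 22 steps. Longest linear sequence: 17 steps (2 to 9, 12, 15 to 22).

**Step 19 (key step).** The excited ketone may be deactivated by energy transfer to the neighbouring biaryl, which has a lower triplet energy, before it abstracts hydrogen. α-Cleavage of the five-membered α-alkoxy ketone and light absorption by the arenes may also consume material. The fallback is thermal; it sets out from 28 and comes back at 32.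
- Lombardo methylenation (CH2Br2, Zn, TiCl4) should give the exocyclic alkene F1.
- A buffered peracid should attack anti to the C8 arm and give the spiro-epoxide F2, with the oxirane oxygen trans to C9.
- (3-Benzyloxy-4-methoxyphenyl)magnesium bromide with catalytic CuI should open the epoxide at its CH2 group and give the tertiary alcohol F3. Its benzyl group is cis to C9, and the isovanillyl ether on O9 is now only a protecting group.
- Hydrolysis of the sulfonate as in step 21 should give the phenol F4.
- Hydrogenolysis as in step 22 removes the benzyl groups and the dialkoxybenzyl ether on O9 and should give 32.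

**Step 20.** The C7' cation sits next to the tertiary carbinol, so a 1,2-shift of a ring bond (ring expansion to a ketone) may compete with hydride capture. The tertiary hydroxyls may also ionise if the mixture is warmed to force the reaction. The fallback sets out from 29 and comes back at 32: hydrogenolysis over Pd(OH)2/C in EtOAc–EtOH cleaves the C7'–O bond and the benzyl ethers without a free cation and should give the tosylate F5; hydrolysis of the sulfonate under argon then gives 32.

**Step 15.** The magnesium enolate carries a β-alkoxy group and may lose the isovanillyl alkoxide by E1cB elimination during the long reaction at room temperature. The sense of induction also rests on the stated assumption. The fallback sets out from 17 and 23 and comes back at 28.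
- The boron aldol of step 4 (n-Bu2BOTf, i-Pr2NEt, −78 °C) should give the syn adduct F10, which has the required C7 and the epimeric C8.
- Steps 16 to 18 applied to F10 should give the Weinreb amide F11, the chloroketone F12 and the cis ketone F13.
- Brief treatment with DBU in CH2Cl2 should equilibrate C8 to the more stable 2,3-trans ketone 28.

**Step 18.** Under base, retro-aldol cleavage of the β-hydroxy ketone, or enolisation toward C8 with loss of the β-alkoxy group, may compete with ether formation. The fallback sets out from 25 and comes back at 28.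
- Et3SiCl and imidazole should give the silyl ether F6.
- LiOOH should give the acid F7.
- Isobutyl chloroformate and N-methylmorpholine, then diazomethane, should give the diazoketone F8.
- HF·pyridine should give the hydroxy diazoketone F9.
- Rh2(OAc)4 (divalent rhodium) in CH2Cl2 closes the ring by O–H insertion under neutral conditions and should give 28.

**Step 5.** The benzylic cation may lose the C2 proton instead of cyclising. That gives a bis-benzylidene succinate, which cyclises more slowly to diastereomeric products and erodes the stereochemical purity of C2. The fallback sets out from 9 and comes back at 11.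
- LiBH4 in wet THF removes the auxiliary, and the primary alcohol lactonises onto the neighbouring ester to give the hydroxy lactone F14.
- TFA then closes the ring in the known manner of α-benzylidene-β-(hydroxybenzyl) lactones and should give the dihydronaphthalene lactone F15.
- LiAlH4 should give 11.

**Step 7.** Delivery of oxygen to the wrong face would give the C3 epimer. The electron-rich epoxide may also be opened at C4 by one of its own hydroxyls if traces of acid are present. The fallback sets out from 11 and comes back at 13: dihydroxylation with OsO4 and TMEDA at −78 °C, directed by hydrogen bonding to the C9 hydroxyl, should give the tetraol F16; ionic deoxygenation of its benzylic C4 hydroxyl (Et3SiH, TFA, CH2Cl2, −40 °C) should give 13.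

## Further compounds

F1 | step 19 | (4R,5S)-5-ArA-4-(IsoV-methoxymethyl)-3-methyleneoxolane | COc1ccc(COC[C@H]2C(=C)CO[C@@H]2c2cc(OC)c(OS(=O)(=O)c3ccc(C)cc3)c(-c3cc([C@H]4c5cc(OCc6ccccc6)c(OC)cc5C[C@@](O)(COCc5ccccc5)[C@@H]4COCc4ccccc4)cc(OC)c3OCc3ccccc3)c2)cc1OCc1ccccc1
F2 | step 19 | spiro-epoxide of F1 (oxirane oxygen trans to C9) | COc1ccc(COC[C@H]2[C@@]3(CO3)CO[C@@H]2c2cc(OC)c(OS(=O)(=O)c3ccc(C)cc3)c(-c3cc([C@H]4c5cc(OCc6ccccc6)c(OC)cc5C[C@@](O)(COCc5ccccc5)[C@@H]4COCc4ccccc4)cc(OC)c3OCc3ccccc3)c2)cc1OCc1ccccc1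
F3 | step 19 | O9-(IsoV-methyl) ether of 30 | COc1ccc(COC[C@H]2[C@@](O)(Cc3ccc(OC)c(OCc4ccccc4)c3)CO[C@@H]2c2cc(OC)c(OS(=O)(=O)c3ccc(C)cc3)c(-c3cc([C@H]4c5cc(OCc6ccccc6)c(OC)cc5C[C@@](O)(COCc5ccccc5)[C@@H]4COCc4ccccc4)cc(OC)c3OCc3ccccc3)c2)cc1OCc1ccccc1
F4 | step 19 | O9-(IsoV-methyl) ether of 31 | COc1ccc(COC[C@H]2[C@@](O)(Cc3ccc(OC)c(OCc4ccccc4)c3)CO[C@@H]2c2cc(OC)c(O)c(-c3cc([C@H]4c5cc(OCc6ccccc6)c(OC)cc5C[C@@](O)(COCc5ccccc5)[C@@H]4COCc4ccccc4)cc(OC)c3OCc3ccccc3)c2)cc1OCc1ccccc1
F5 | step 20 | ring A O-tosylate of 32 | COc1ccc(C[C@@]2(O)CO[C@H](c3cc(OC)c(OS(=O)(=O)c4ccc(C)cc4)c(-c4cc([C@H]5c6cc(O)c(OC)cc6C[C@@](O)(CO)[C@@H]5CO)cc(OC)c4O)c3)[C@H]2CO)cc1O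
F6 | step 18 | O-triethylsilyl ether of 25 | COc1ccc(COC[C@H]([C@H](O[Si](CC)(CC)CC)c2cc(OC)c(OS(=O)(=O)c3ccc(C)cc3)c(-c3cc([C@H]4c5cc(OCc6ccccc6)c(OC)cc5C[C@@](O)(COCc5ccccc5)[C@@H]4COCc4ccccc4)cc(OC)c3OCc3ccccc3)c2)C(=O)N2[C@@H](Cc3ccccc3)COC2=O)cc1OCc1ccccc1
F7 | step 18 | (2R,3S)-3-ArA-2-(IsoV-methoxymethyl)-3-(triethylsilyloxy)propanoic acid | COc1ccc(COC[C@H]([C@H](O[Si](CC)(CC)CC)c2cc(OC)c(OS(=O)(=O)c3ccc(C)cc3)c(-c3cc([C@H]4c5cc(OCc6ccccc6)c(OC)cc5C[C@@](O)(COCc5ccccc5)[C@@H]4COCc4ccccc4)cc(OC)c3OCc3ccccc3)c2)C(=O)O)cc1OCc1ccccc1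
F8 | step 18 | (3R,4S)-4-ArA-1-diazo-3-(IsoV-methoxymethyl)-4-(triethylsilyloxy)butan-2-one | COc1ccc(COC[C@H]([C@H](O[Si](CC)(CC)CC)c2cc(OC)c(OS(=O)(=O)c3ccc(C)cc3)c(-c3cc([C@H]4c5cc(OCc6ccccc6)c(OC)cc5C[C@@](O)(COCc5ccccc5)[C@@H]4COCc4ccccc4)cc(OC)c3OCc3ccccc3)c2)C(=O)C=[N+]=[N-])cc1OCc1ccccc1
F9 | step 18 | (3R,4S)-4-ArA-1-diazo-4-hydroxy-3-(IsoV-methoxymethyl)butan-2-one | COc1ccc(COC[C@H]([C@H](O)c2cc(OC)c(OS(=O)(=O)c3ccc(C)cc3)c(-c3cc([C@H]4c5cc(OCc6ccccc6)c(OC)cc5C[C@@](O)(COCc5ccccc5)[C@@H]4COCc4ccccc4)cc(OC)c3OCc3ccccc3)c2)C(=O)C=[N+]=[N-])cc1OCc1ccccc1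
F10 | step 15 | (2S,3S) syn-aldol adduct (C8 epimer of 25) | COc1ccc(COC[C@@H]([C@H](O)c2cc(OC)c(OS(=O)(=O)c3ccc(C)cc3)c(-c3cc([C@H]4c5cc(OCc6ccccc6)c(OC)cc5C[C@@](O)(COCc5ccccc5)[C@@H]4COCc4ccccc4)cc(OC)c3OCc3ccccc3)c2)C(=O)N2[C@@H](Cc3ccccc3)COC2=O)cc1OCc1ccccc1
F11 | step 15 | C8 epimer of 26 | COc1ccc(COC[C@@H]([C@H](O)c2cc(OC)c(OS(=O)(=O)c3ccc(C)cc3)c(-c3cc([C@H]4c5cc(OCc6ccccc6)c(OC)cc5C[C@@](O)(COCc5ccccc5)[C@@H]4COCc4ccccc4)cc(OC)c3OCc3ccccc3)c2)C(=O)N(C)OC)cc1OCc1ccccc1
F12 | step 15 | C8 epimer of 27 | COc1ccc(COC[C@@H]([C@H](O)c2cc(OC)c(OS(=O)(=O)c3ccc(C)cc3)c(-c3cc([C@H]4c5cc(OCc6ccccc6)c(OC)cc5C[C@@](O)(COCc5ccccc5)[C@@H]4COCc4ccccc4)cc(OC)c3OCc3ccccc3)c2)C(=O)CCl)cc1OCc1ccccc1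
F13 | step 15 | (4S,5S) cis ketone (C8 epimer of 28) | COc1ccc(COC[C@@H]2C(=O)CO[C@@H]2c2cc(OC)c(OS(=O)(=O)c3ccc(C)cc3)c(-c3cc([C@H]4c5cc(OCc6ccccc6)c(OC)cc5C[C@@](O)(COCc5ccccc5)[C@@H]4COCc4ccccc4)cc(OC)c3OCc3ccccc3)c2)cc1OCc1ccccc1
F14 | step 5 | (E)-α-benzylidene-β-(hydroxybenzyl)-γ-butyrolactone from 9 | O=C1OC[C@H]([C@H](O)c2cc(OC)c(OCc3ccccc3)c(Br)c2)/C1=C\c1ccc(OCc2ccccc2)c(OC)c1
F15 | step 5 | (1S,2R) 1-aryl-1,2-dihydronaphthalene lactone | O=C1OC[C@H]2C1=Cc1cc(OC)c(OCc3ccccc3)cc1[C@@H]2c1cc(OC)c(OCc2ccccc2)c(Br)c1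
F16 | step 7 | 3,4-cis-diol of 11 (both hydroxyls on the face of the C2 hydroxymethyl group) | OC[C@]1(O)[C@@H](O)c2cc(OC)c(OCc3ccccc3)cc2[C@H](c2cc(OC)c(OCc3ccccc3)c(Br)c2)[C@H]1CO
A1 | alternative 1 | target monoacetate (isovanillyl O-acetate) | COc1ccc(C[C@@]2(O)CO[C@H](c3cc(OC)c(O)c(-c4cc([C@H]5c6cc(O)c(OC)cc6C[C@@](O)(CO)[C@@H]5CO)cc(OC)c4O)c3)[C@H]2CO)cc1OC(C)=O
A2 | alternative 1 | bis-oxolane dimer (vanillyl oxolane on ring C and O-acetylisovanillyl oxolane on ring A) | COc1ccc(C[C@@]2(O)CO[C@H](c3cc(OC)c(O)c(-c4cc([C@H]5OC[C@](O)(Cc6ccc(O)c(OC)c6)[C@@H]5CO)cc(OC)c4O)c3)[C@H]2CO)cc1OC(C)=O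
A3 | alternative 2 | tetralin with ring D silylated at the future phenol carbon | COc1cc(C2OCCO2)cc(-c3cc([C@H]4c5cc6c(OC)cc5C[C@]5(OC(C)(C)OC5)[C@@H]4CO[Si]6(C(C)C)C(C)C)cc(OC)c3OCc3ccccc3)c1OCc1ccccc1
A4 | alternative 2 | silicon-tethered triyne | COc1cc(C2OCCO2)cc(-c3cc([C@@H](C#C)[C@@H](CO[Si](C(C)C)(C(C)C)C#COC)[C@@]4(CC#C)COC(C)(C)O4)cc(OC)c3OCc3ccccc3)c1OCc1ccccc1
A5 | alternative 3 | fully protected target with ring C formed as its silyl ether | COc1ccc(C[C@@]2(O[Si](CC)(CC)CC)CO[C@H](c3cc(OC)c(OCc4ccccc4)c(-c4cc([C@H]5c6cc(OCc7ccccc7)c(OC)cc6C[C@]6(OC(C)(C)OC6)[C@@H]5COCc5ccccc5)cc(OC)c4O[Si](C(C)C)(C(C)C)C(C)C)c3)[C@H]2COCc2ccccc2)cc1OCc1ccccc1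
A6 | alternative 3 | 3-methoxy-5-(tetralin-1-yl)-2-pyrone | COC1=CC([C@H]2c3cc(OCc4ccccc4)c(OC)cc3C[C@]3(OC(C)(C)OC3)[C@@H]2COCc2ccccc2)=COC1=O
A7 | alternative 3 | ring A triisopropylsilyl ynol ether of the protected oxolane half | COc1ccc(C[C@@]2(O[Si](CC)(CC)CC)CO[C@H](c3cc(OC)c(OCc4ccccc4)c(C#CO[Si](C(C)C)(C(C)C)C(C)C)c3)[C@H]2COCc2ccccc2)cc1OCc1ccccc1
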